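**Strategy.** The propane linker is cut at its bond to ring A (B-alkyl Suzuki coupling), and ring B is traced back to an aryl 1,1-dimethylpropargyl ether. The key step closes the pyran ring by joining the arene carbon C4a to the alkyne terminus C4 in a gold-catalysed 6-endo-dig hydroarylation. It exploits the fact that the ether oxygen O1 on C8a has only one unsubstituted ortho carbon, C4a, because C8 carries oxygen, so the ring can close in one sense only. The precursor is a 2-bromo-5-silyloxy-4-propargyloxybenzaldehyde: its formyl group first makes the para OH selectively alkylable and later grows into the linker, and its bromine becomes the C5 prenyl group.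

Key step: step 4

Remark: the target has no stereocentre and no configured double bond, so nothing stereochemical has to be set. TBS = tert-butyldimethylsilyl; atom numbers C2–C8a refer to the 2H-chromene of ring B.

**Route**

Step 1
Reactants: 1 2-bromo-4,5-dimethoxybenzaldehyde
Product: 2 2-bromo-4,5-dihydroxybenzaldehyde
Conditions: BBr3 (3 equiv), CH2Cl2, −78 °C to rt; aqueous work-up
Reagents that add atoms: none
Why: Lewis-acid cleavage of both aryl methyl ethers (BBr3 demethylation) should leave the aldehyde and the aryl bromide untouched.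

Step 2
Reactants: 2 2-bromo-4,5-dihydroxybenzaldehyde
Product: 3 2-bromo-5-hydroxy-4-[(2-methylbut-3-yn-2-yl)oxy]benzaldehyde
Conditions: 3-chloro-3-methylbut-1-yne (1.2 equiv), DBU (1.05 equiv), CuCl2 (1 mol %), MeCN, 0 °C, N2
Reagents that add atoms: 3-chloro-3-methylbut-1-yne, C#CC(C)(C)Cl
Why: Copper-catalysed propargylic etherification of a phenol should occur at the OH para to the formyl group only, because that OH is far more acidic and one equivalent of base forms only its phenoxide.

Step 3
Reactants: 3 2-bromo-5-hydroxy-4-[(2-methylbut-3-yn-2-yl)oxy]benzaldehyde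
Product: 4 2-bromo-5-[(tert-butyldimethylsilyl)oxy]-4-[(2-methylbut-3-yn-2-yl)oxy]benzaldehyde
Conditions: TBSCl, imidazole, DMF, rt
Reagents that add atoms: tert-butyldimethylsilyl chloride, CC(C)(C)[Si](C)(C)Cl
Why: Standard silylation of the remaining phenol masks the oxygen next to the propargyl ether before the π-acid step.

Step 4
Reactants: 4 2-bromo-5-[(tert-butyldimethylsilyl)oxy]-4-[(2-methylbut-3-yn-2-yl)oxy]benzaldehyde
Product: 5 5-bromo-8-[(tert-butyldimethylsilyl)oxy]-2,2-dimethyl-2H-chromene-6-carbaldehyde
Conditions: [(t-Bu)2(2-biphenylyl)PAu(NCMe)]SbF6 (3 mol %), ClCH2CH2Cl, 50 °C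
Reagents that add atoms: none
Why: The cationic monovalent gold complex binds the terminal alkyne of 4, and the arene carbon ortho to the ether oxygen (future C4a) attacks the terminal alkyne carbon (future C4) anti to gold; rearomatisation of the arenium ion and protodeauration of the vinylgold species release the 2H-chromene and the catalyst. The closest known reaction type is the gold- or platinum-catalysed intramolecular hydroarylation of aryl propargyl ethers to 2H-chromenes. The pyran ring closes in the 6-endo-dig mode through the C4–C4a bond, helped by the gem-dimethyl group, which also disfavours the 5-exo path. No stereocentre is formed. Regioselectivity is fixed because the ether oxygen has only one free ortho carbon (the other carries OTBS), and this carbon is ortho to oxygen, ortho to bromine and meta to the formyl group, the site to which all three substituents direct an electrophile. Chemoselectivity needs the neighbouring oxygen to stay silent, which the bulky, weakly nucleophilic silyl ether secures (a free OH would add 6-exo-dig), and the aldehyde and the aryl bromide are inert to the π-acid.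

Step 5
Reactants: 5 5-bromo-8-[(tert-butyldimethylsilyl)oxy]-2,2-dimethyl-2H-chromene-6-carbaldehyde
Product: 6 8-[(tert-butyldimethylsilyl)oxy]-2,2-dimethyl-5-(3-methylbut-2-en-1-yl)-2H-chromene-6-carbaldehyde
Conditions: tributyl(3-methylbut-2-en-1-yl)stannane, Pd(PPh3)4 (5 mol %), DMF, 90 °C
Reagents that add atoms: tributyl(3-methylbut-2-en-1-yl)stannane, CCCC[Sn](CCCC)(CCCC)CC=C(C)C
Why: Stille coupling of an aryl bromide activated by the ortho formyl group should transfer the prenyl group through its primary carbon, giving the linear prenyl arene.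

Step 6
Reactants: 6 8-[(tert-butyldimethylsilyl)oxy]-2,2-dimethyl-5-(3-methylbut-2-en-1-yl)-2H-chromene-6-carbaldehyde
Product: 7 {8-[(tert-butyldimethylsilyl)oxy]-2,2-dimethyl-5-(3-methylbut-2-en-1-yl)-2H-chromen-6-yl}methanol
Conditions: NaBH4, MeOH/THF, 0 °C
Reagents that add atoms: none
Why: Borohydride 1,2-reduction of the aldehyde should not touch the alkenes or the aryl silyl ether at 0 °C.

Step 7
Reactants: 7 {8-[(tert-butyldimethylsilyl)oxy]-2,2-dimethyl-5-(3-methylbut-2-en-1-yl)-2H-chromen-6-yl}methanol
Product: 8 tert-butyl{[6-(chloromethyl)-2,2-dimethyl-5-(3-methylbut-2-en-1-yl)-2H-chromen-8-yl]oxy}dimethylsilane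
Conditions: PPh3, CCl4, CH2Cl2, rt; used crude
Reagents that add atoms: carbon tetrachloride, ClC(Cl)(Cl)Cl
Why: Appel chlorination works under neutral conditions without electrophilic chlorine, so the electron-rich benzylic chloride should form without attack on the prenyl or chromene alkenes.

Step 8
Reactants: 8 tert-butyl{[6-(chloromethyl)-2,2-dimethyl-5-(3-methylbut-2-en-1-yl)-2H-chromen-8-yl]oxy}dimethylsilane
Product: 9 tert-butyl{[2,2-dimethyl-5-(3-methylbut-2-en-1-yl)-6-(prop-2-en-1-yl)-2H-chromen-8-yl]oxy}dimethylsilane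
Conditions: CH2=CHMgBr, CuI (10 mol %), THF, −30 to 0 °C
Reagents that add atoms: vinylmagnesium bromide, C=C[Mg]Br
Why: Copper-catalysed coupling of a vinyl Grignard reagent with a benzylic chloride (Kochi-type) should give the allyl arene.

Step 9
Reactants: 10 4-bromobenzene-1,3-diol (4-bromoresorcinol)
Product: 11 1-bromo-2,4-bis[(tert-butyldimethylsilyl)oxy]benzene
Conditions: TBSCl (2.3 equiv), imidazole, DMF, rt
Reagents that add atoms: tert-butyldimethylsilyl chloride, CC(C)(C)[Si](C)(C)Cl
Why: Standard silylation of both phenols gives the same protecting group on all three phenols that are free in the target.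

Step 10
Reactants: 11 1-bromo-2,4-bis[(tert-butyldimethylsilyl)oxy]benzene
Product: 12 1-(2-methylbut-3-en-2-yl)-2,4-bis[(tert-butyldimethylsilyl)oxy]benzene
Conditions: prenylBpin (1.5 equiv), Pd(OAc)2 (3 mol %), 1,1'-bis(di-tert-butylphosphino)ferrocene (3.6 mol %), K3PO4 (aq.), THF, 50 °C
Reagents that add atoms: 4,4,5,5-tetramethyl-2-(3-methylbut-2-en-1-yl)-1,3,2-dioxaborolane, CC(C)=CCB1OC(C)(C)C(C)(C)O1
Why: In the γ-selective Suzuki–Miyaura coupling of allylboron reagents, SE2' transmetalation puts the tertiary carbon on palladium and the bulky chelating bisphosphine should make reductive elimination faster than isomerisation to the primary allyl, giving the 1,1-dimethylallyl arene.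

Step 11
Reactants: 12 1-(2-methylbut-3-en-2-yl)-2,4-bis[(tert-butyldimethylsilyl)oxy]benzene
Product: 13 1-bromo-5-(2-methylbut-3-en-2-yl)-2,4-bis[(tert-butyldimethylsilyl)oxy]benzene
Conditions: NBS (1.0 equiv), MeCN, 0 °C
Reagents that add atoms: N-bromosuccinimide, O=C1CCC(=O)N1Br
Why: Electrophilic aromatic bromination should go to the carbon para to one silyloxy group and ortho to the other (the position between the two oxygens is blocked sterically), while the hindered monosubstituted alkene is much less nucleophilic than the ring.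

Step 12
Reactants: 9 tert-butyl{[2,2-dimethyl-5-(3-methylbut-2-en-1-yl)-6-(prop-2-en-1-yl)-2H-chromen-8-yl]oxy}dimethylsilane; 13 1-bromo-5-(2-methylbut-3-en-2-yl)-2,4-bis[(tert-butyldimethylsilyl)oxy]benzene
Product: 15 tris(tert-butyldimethylsilyl) ether of kazinol K, via alkylborane 14 (not isolated)
Conditions: 9 (1.3 equiv), 9-BBN (1.25 equiv), THF, 0 °C to rt; then 13 (1.0 equiv), Pd(OAc)2 (5 mol %), SPhos (10 mol %), K3PO4 (3 M aq.), THF, 60 °C
Reagents that add atoms: none
Why: 9-BBN should hydroborate only the monosubstituted allyl alkene of 9 (anti-Markovnikov; the prenyl and chromene alkenes are far slower), and because 9 is in excess over 9-BBN no B–H remains to touch the 1,1-dimethylallyl group of 13 in the following B-alkyl Suzuki–Miyaura coupling.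

Step 13
Reactants: 15 tris(tert-butyldimethylsilyl) ether of kazinol K
Product: 16 kazinol K
Conditions: Bu4NF (3.3 equiv), AcOH (3.3 equiv), THF, 0 °C
Reagents that add atoms: none
Why: Buffered fluoride desilylation should free all three phenols without acid, so the chromene, the prenyl group and the 1,1-dimethylallyl group next to a phenol are not at risk.

**Compound list**

1 | 2-bromo-4,5-dimethoxybenzaldehyde | O=Cc1cc(OC)c(OC)cc1Br | starting material
2 | 2-bromo-4,5-dihydroxybenzaldehyde | O=Cc1cc(O)c(O)cc1Br | intermediate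
3 | 2-bromo-5-hydroxy-4-[(2-methylbut-3-yn-2-yl)oxy]benzaldehyde | O=Cc1cc(O)c(OC(C)(C)C#C)cc1Br | intermediate
4 | 2-bromo-5-[(tert-butyldimethylsilyl)oxy]-4-[(2-methylbut-3-yn-2-yl)oxy]benzaldehyde | O=Cc1cc(O[Si](C)(C)C(C)(C)C)c(OC(C)(C)C#C)cc1Br | intermediate
5 | 5-bromo-8-[(tert-butyldimethylsilyl)oxy]-2,2-dimethyl-2H-chromene-6-carbaldehyde | O=Cc1cc(O[Si](C)(C)C(C)(C)C)c2OC(C)(C)C=Cc2c1Br | intermediate
6 | 8-[(tert-butyldimethylsilyl)oxy]-2,2-dimethyl-5-(3-methylbut-2-en-1-yl)-2H-chromene-6-carbaldehyde | O=Cc1cc(O[Si](C)(C)C(C)(C)C)c2OC(C)(C)C=Cc2c1CC=C(C)C | intermediate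
7 | {8-[(tert-butyldimethylsilyl)oxy]-2,2-dimethyl-5-(3-methylbut-2-en-1-yl)-2H-chromen-6-yl}methanol | OCc1cc(O[Si](C)(C)C(C)(C)C)c2OC(C)(C)C=Cc2c1CC=C(C)C | intermediate
8 | tert-butyl{[6-(chloromethyl)-2,2-dimethyl-5-(3-methylbut-2-en-1-yl)-2H-chromen-8-yl]oxy}dimethylsilane | ClCc1cc(O[Si](C)(C)C(C)(C)C)c2OC(C)(C)C=Cc2c1CC=C(C)C | intermediate
9 | tert-butyl{[2,2-dimethyl-5-(3-methylbut-2-en-1-yl)-6-(prop-2-en-1-yl)-2H-chromen-8-yl]oxy}dimethylsilane | C=CCc1cc(O[Si](C)(C)C(C)(C)C)c2OC(C)(C)C=Cc2c1CC=C(C)C | intermediate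
10 | 4-bromobenzene-1,3-diol | Oc1ccc(Br)c(O)c1 | starting material
11 | 1-bromo-2,4-bis[(tert-butyldimethylsilyl)oxy]benzene | CC(C)(C)[Si](C)(C)Oc1ccc(Br)c(O[Si](C)(C)C(C)(C)C)c1 | intermediate
12 | 1-(2-methylbut-3-en-2-yl)-2,4-bis[(tert-butyldimethylsilyl)oxy]benzene | C=CC(C)(C)c1ccc(O[Si](C)(C)C(C)(C)C)cc1O[Si](C)(C)C(C)(C)C | intermediate
13 | 1-bromo-5-(2-methylbut-3-en-2-yl)-2,4-bis[(tert-butyldimethylsilyl)oxy]benzene | C=CC(C)(C)c1cc(Br)c(O[Si](C)(C)C(C)(C)C)cc1O[Si](C)(C)C(C)(C)C | intermediate
14 | 9-{3-[8-[(tert-butyldimethylsilyl)oxy]-2,2-dimethyl-5-(3-methylbut-2-en-1-yl)-2H-chromen-6-yl]propyl}-9-borabicyclo[3.3.1]nonane (not isolated) | CC(C)=CCc1c(CCCB3C4CCCC3CCC4)cc(O[Si](C)(C)C(C)(C)C)c2OC(C)(C)C=Cc12 | intermediate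
15 | tris(tert-butyldimethylsilyl) ether of kazinol K (silyl groups on the ring B phenol at C8 and on both ring A phenols) | C=CC(C)(C)c1cc(CCCc2cc(O[Si](C)(C)C(C)(C)C)c3OC(C)(C)C=Cc3c2CC=C(C)C)c(O[Si](C)(C)C(C)(C)C)cc1O[Si](C)(C)C(C)(C)C | intermediate
16 | kazinol K | C=CC(C)(C)c1cc(CCCc2cc(O)c3c(c2CC=C(C)C)C=CC(C)(C)O3)c(O)cc1O | target

**Step count.** Total: 13 steps. Longest linear sequence: 10 steps (steps 1–8, 12, 13); ring A fragment: 3 steps (9–11).

**Steps most likely to fail**

1. Step 10 (γ-selective prenyl coupling). The allylpalladium species may isomerise to its primary terminus before reductive elimination, which would give the linear prenyl arene. The ortho silyloxy group may also slow reductive elimination at the quaternary carbon, so that protodebromination and base-induced desilylation take over. Fallback: setting out from 11, palladium-catalysed α-arylation of the lithium enolate of methyl isobutyrate (LiNCy2, Pd(dba)2, P(t-Bu)3, toluene, rt) should give methyl 2-{2,4-bis[(tert-butyldimethylsilyl)oxy]phenyl}-2-methylpropanoate F1. Reduction with i-Bu2AlH (toluene, −78 °C) should give 2-{2,4-bis[(tert-butyldimethylsilyl)oxy]phenyl}-2-methylpropanal F2. Wittig methylenation (Ph3PCH3Br, KOt-Bu, THF, 0 °C) should then give 12, where the route resumes.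

2. Step 4 (key hydroarylation). The arene is deactivated by the formyl group and the bromine, so attack on the gold-bound alkyne may be slow. Hydration of the alkyne or ionisation of the tertiary propargyl ether could then compete. Fallback: setting out from 4, iodonium-induced 6-endo-dig cyclisation (I2, NaHCO3, MeNO2, rt) uses a stronger, irreversible electrophile and should give 5-bromo-8-[(tert-butyldimethylsilyl)oxy]-3-iodo-2,2-dimethyl-2H-chromene-6-carbaldehyde F3. Radical deiodination (Bu3SnH 1.1 equiv, Et3B, air, toluene, 0 °C; the vinyl C–I bond reacts much faster than the aryl C–Br bond) should return 5.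

3. Step 2 (selective propargylation). Alkylation may occur at both oxygens or at the less acidic one, and the catecholate may be oxidised or may sequester the copper catalyst. Fallback: setting out from 2, double silylation (TBSCl 2.3 equiv, imidazole, DMF) should give 2-bromo-4,5-bis[(tert-butyldimethylsilyl)oxy]benzaldehyde F4. Brief treatment with K2CO3 (0.2 equiv) in MeOH at 0 °C should cleave only the silyl ether para to the formyl group, which has the better phenoxide leaving group, and give 2-bromo-5-[(tert-butyldimethylsilyl)oxy]-4-hydroxybenzaldehyde F5. Propargylation of this single phenol under the conditions of step 2 should give 4, where the route resumes.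

**Further compounds**

F1 | step 10 | methyl 2-{2,4-bis[(tert-butyldimethylsilyl)oxy]phenyl}-2-methylpropanoate | COC(=O)C(C)(C)c1ccc(O[Si](C)(C)C(C)(C)C)cc1O[Si](C)(C)C(C)(C)C
F2 | step 10 | 2-{2,4-bis[(tert-butyldimethylsilyl)oxy]phenyl}-2-methylpropanal | O=CC(C)(C)c1ccc(O[Si](C)(C)C(C)(C)C)cc1O[Si](C)(C)C(C)(C)C
F3 | step 4 | 5-bromo-8-[(tert-butyldimethylsilyl)oxy]-3-iodo-2,2-dimethyl-2H-chromene-6-carbaldehyde | O=Cc1cc(O[Si](C)(C)C(C)(C)C)c2OC(C)(C)C(I)=Cc2c1Br
F4 | step 2 | 2-bromo-4,5-bis[(tert-butyldimethylsilyl)oxy]benzaldehyde | O=Cc1cc(O[Si](C)(C)C(C)(C)C)c(O[Si](C)(C)C(C)(C)C)cc1Br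
F5 | step 2 | 2-bromo-5-[(tert-butyldimethylsilyl)oxy]-4-hydroxybenzaldehyde | O=Cc1cc(O[Si](C)(C)C(C)(C)C)c(O)cc1Br
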